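**The pitfall.** The ratio of target peak to cross product peak is not a constant of the chemistry. It reads 0.305 in the summer run and 0.202 in the noon run at the same temperature, and the second substrate charge differs between them.

| flask | starting material | second substrate | gas | temperature | remark | time |
|---|---|---|---|---|---|---|
| summer | 0.40 M | 0.80 M | 200 mM (held) | 20 °C | run made earlier |  |
| dusk | 1.6 M | 0.80 M | 200 mM (held) | 53 °C | run made earlier |  |
| noon | 0.80 M | 1.2 M | 200 mM (held) | 20 °C | run made earlier |  |
| gamma | 0.80 M | 0.800 M | 200 mM (held) | 5 °C |  | 5.0 h |
| delta | 0.80 M | 0.800 M | 200 mM (held) | 35 °C |  | 5.0 h |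
| beta | 0.80 M | 0.800 M | 200 mM (held) | 65 °C |  | 5.0 h |

summer run (percent of the starting material charged)

| time / h | target / % | cross product / % |
|---|---|---|
| 0.167 | 8.6 | 36.0 |
| 0.500 | 16.7 | 59.6 |
| 1.00 | 21.8 | 66.8 |
| 1.33 | 22.1 | 68.6 |
| 2.00 | 21.4 | 69.0 |
| 2.50 | 21.1 | 69.2 |

dusk run (percent of the starting material charged)

| time / min | target / % | cross product / % |
|---|---|---|
| 2.50 | 2.3 | 47.0 |
| 4.00 | 2.1 | 49.1 |
| 6.00 | 3.5 | 50.1 |
| 12.0 | 5.0 | 49.9 |
| 15.0 | 5.2 | 48.7 |
| 30.0 | 5.1 | 49.1 |

noon run (percent of the starting material charged)

| time / h | target / % | cross product / % |
|---|---|---|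
| 0.200 | 7.5 | 50.6 |
| 0.417 | 11.7 | 64.1 |
| 0.667 | 14.2 | 71.5 |
| 1.33 | 15.2 | 75.2 |
| 2.50 | 15.2 | 75.3 |

(each reading ± 0.5 percentage points)

- the flask that comes out highest in share of target in all that became target or cross product or side product, or "all alike" when all lie within 1.5 percentage points (gamma / delta / beta / all alike)
- share of target in all that became target or cross product or side product, gamma
- share of target in all that became target or cross product or side product, delta
- share of target in all that became target or cross product or side product, beta

- percentages count the starting material that a species holds: one side product counts as two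
- at the start none of the gas is in solution

**The ladder.** In the dusk run, cross product has taken nearly all of the second substrate by 2.50 min. Target climbs from 2.3% to 5.0% after that, so on this rung it lags behind cross product. The summer run stands one rung slower: cross product holds 36.0% at 0.167 h, and both products level off near 1.33 h, later than dusk's 12.0 min.

**The crossing.** Dissolved gas starts at zero and fills towards a saturation level of 200 mM; this reckoning takes it at that level, so target forms in proportion to starting material, while cross product forms in proportion to starting material and second substrate. The two hand over control at a crossing concentration, a selectivity factor with units: the second substrate level at which both routes run equally fast, read as 0.199 M in the summer run. It equals target divided by the logarithm of charged second substrate over the second substrate that cross product has left. Noon, at the same temperature as summer, reads 0.174 M. Dusk reads 0.0203 M, a rough reading, since its small remainder carries the scatter.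

**The reckoning.** A straight line for the logarithm of the crossing against temperature, drawn through summer and dusk, gives 0.0705 M for delta and, carried past dusk, 0.00886 M for beta. Gamma lies colder than any reading, so this reckoning keeps 0.199 M there. It assumes each flask uses up its starting material, keeps summer's 90.3% in target and cross product, and takes a first logarithm 1.18. One further pass gives target shares of 23.4%, 14.1% and 2.44% for gamma, delta and beta.

**The forecast.** It names gamma, with 40%, 11% and 2.5%, on the ground that “target selectivity falls steeply on warming”, and it stands above this reckoning for gamma.

**The result.** Gamma, delta and beta give 25.1%, 13.9% and 3.88%, so gamma comes out highest.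

    starting material + partner → target (k = 3.60 × 10⁻⁴ M⁻¹ s⁻¹, Ea = 65.0 kJ mol⁻¹)
    second substrate + partner → second product (k = 1.50 × 10⁻⁴ M⁻¹ s⁻¹, Ea = 56.0 kJ mol⁻¹)
    starting material + second substrate → cross product (k = 2.30 × 10⁻⁴ M⁻¹ s⁻¹, Ea = 71.0 kJ mol⁻¹)
    starting material + target → side product (k = 1.80 × 10⁻⁴ M⁻¹ s⁻¹, Ea = 78.0 kJ mol⁻¹)
    gas ⇌ partner, rate k5*(csat - [partner]) (kL = 0.00720 s⁻¹)
    partner → decomposed reagent (k = 1.80 × 10⁻⁵ s⁻¹, Ea = 86.0 kJ mol⁻¹)
    (constants at 5 °C)

**Crossing regained.** The same quotient, which counts the second substrate lost to cross product and not that lost to second product, falls on warming: 0.251 M in gamma, above summer's 0.199 M, then 0.0945 M in delta and 0.0150 M in beta. The neighbour at 50 °C lies midway between delta and beta, so the geometric mean of their crossings, with that neighbour's 79.1% of cross product, gives 7.36% target, and the neighbour holds 8.14%.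

The data stem from a simulated flask for an exercise; the scatter is artificial.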